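**Remark on the chemistry:** flavone locants are used for rings A and C (O1, C2, C3, C4, C4a, C5–C8, C8a) and primed locants for the piperidine. The target is taken as the neutral free base with C2' of R configuration. The connectivity of 9, 14 and 16 is self-consistent and needed no correction; the changes are a two-step access to 14 through an ester-derived ynolate and thermal instead of silver-salt activation of the cycloaddition.

## Structural features

The target is a flavone: benzo ring A and γ-pyranone ring C share the C4a–C8a bond, and phenyl ring B sits on C2. Ring A is pentasubstituted, with OMe at C5, H at C6, OH at C7 and a piperidine (ring D) bonded to C8 through C2'. C2' is the only stereocentre (R) and has no stereogenic neighbour, so the problem is one of absolute configuration only. C2' is benzylic, carries the basic nitrogen, and is flanked by the ortho 7-OH, the ortho ring oxygen O1 and a para methoxy group. Acid or base can therefore open the C2'–N bond reversibly through a benzylic cation or an ortho-quinone methide and racemise it. The γ-pyranone is also open to hard nucleophiles at C2, and the free amino phenol is zwitterion-prone. The real difficulty is joining a configurationally intact 2-piperidyl carbon to C8, the most hindered ring-A position, without C6/C8 ambiguity. The route uses the fact that C4a, C5, C6 and C8a, with their oxygen pattern, are the diene carbons of a 2-pyrone fused to ring C, whose lactone unit O8–C7 leaves as CO2. C7 and C8, with the phenol oxygen and the piperidine, map onto a silyl ynol ether made from pipecolic acid, so ring A is built last, around the stereocentre.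

## Logic of the disconnections

18 from 17: only the N1'–C(carbamate) bond is cut. Keeping the nitrogen acylated until the last operation makes every earlier intermediate non-basic and removes the amine as a leaving group at the benzylic centre. The forward step must be a brief, cold acidolysis so that C2' does not ionise.

17 from 16: the O7–Si bond is cut. The silyl group is the residue of the ynol ether and costs no separate protection step. The forward step needs a fluoride source buffered enough to spare the γ-pyranone.

16 from 9 and 14, through 15: C8–C8a and C6–C7 are cut and the O8–C7(=O) bridge is restored. This opens ring A and splits the molecule into an achiral bicyclic diene and a chiral-pool alkyne of similar size. The whole ring-A substitution pattern and the C8/C6 question are settled by construction. The forward step must be a [4+2] addition of defined orientation, chemoselective for the pyrone diene, under conditions that leave C2' alone.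

9 from 5 and 7, through 8: O1–C2 and C4–C4a are cut. The nucleophile is symmetric and its central oxygen is already methylated, so there is no regiochemical choice. The forward step must acylate carbon and not oxygen, and close 6-endo and not 5-exo.

7 from 6: C–Cl is exchanged for C–OH. The activation must be mild because the ynoic acid self-condenses on heating.

5 from 4, 4 from 3, 3 from 1 through 2: the anhydride C–O bond, the two ester O–CH3 bonds and the enol-ether O–CH3 bond are cut in turn. The methoxy group that becomes the C5 substituent is fixed on a symmetric five-carbon chain before any ring exists. The forward steps must keep the enol ether through hydrolysis and avoid decarboxylation.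

14 from 11 through 12 and 13, and 11 from 10: the O–Si bond is cut and the alkyne carbon bonded to C2' is excised from between C2' and the former carboxyl carbon. The carboxyl carbon of 10 thus becomes C7 with its oxygen attached, and C2' comes from the chiral pool. The forward step needs a one-carbon insertion in which C2' migrates with retention, is never enolised, and the ynolate is silylated on oxygen.

## Other disconnections considered

Alternative 1: the cut is N1'–C2'. A chiral BINOL-derived phosphoric acid would protonate C3' of N-[(4E)-5-(7-hydroxy-5-methoxy-4-oxo-2-phenyl-4H-chromen-8-yl)pent-4-en-1-yl]-2-nitrobenzenesulfonamide A1. The sulfonamide nitrogen would then add to C2' of the ion-paired ortho-quinone methide to give 7-hydroxy-5-methoxy-8-[(2R)-1-(2-nitrophenylsulfonyl)piperidin-2-yl]-2-phenyl-4H-chromen-4-one A2.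
- In favour: the stereocentre is made catalytically on an intact, cheap flavone core, either enantiomer is available by choice of catalyst, and the nosyl group comes off with a thiolate without acid.
- Against: the 7-hydroxyl is a vinylogous acid through C4=O, so dearomatising ring A to the quinone methide is uphill. Facial control in a six-membered closure of this kind is not secured by any substrate element. The same ionisation that forms the C2'–N bond can reverse it and erode the configuration.
- Comparison: on structure it must first solve C8-versus-C6 functionalisation, which the chosen plan avoids. On mechanism neither key step has direct precedent, so the two are equal. It is better in not depending on D-pipecolic acid and in needing no organolithium chemistry. It is worse in that the chosen plan only has to preserve a stereocentre and not create one under equilibrating conditions. Step economy is about equal.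

Alternative 2: the cuts are C5'–C6' and N1'–C6'. Rh(acac)(CO)2 with BIPHEPHOS under synthesis gas would hydroformylate the terminal carbon of tert-butyl N-[(1R)-1-(7-benzyloxy-5-methoxy-4-oxo-2-phenyl-4H-chromen-8-yl)but-3-en-1-yl]carbamate A3, carbon monoxide A4 supplying C6'. The aldehyde would condense with the carbamate N–H to give tert-butyl (2R)-2-(7-benzyloxy-5-methoxy-4-oxo-2-phenyl-4H-chromen-8-yl)-3,4-dihydro-2H-pyridine-1-carboxylate A5.
- In favour: linear hydroformylation with this ligand and closure onto a carbamate is an established reaction type, so on precedent of the key step this alternative is better than the chosen plan. C2' would be set earlier by auxiliary-controlled allylation of an imine, a dependable method. One hydrogenation could saturate C5'=C6' and remove the benzyl group together.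
- Against: pressurised A4 and hydrogen are a safety burden. The hydrogenation must spare C2=C3 of ring C and the benzylic C2'–N bond. A C8 aldehyde must be made regioselectively, and the auxiliary put on and exchanged for the carbamate.
- Comparison: better on mechanistic confidence, equal in the endgame (same cold acid deprotection, same lability of C2'), worse in convergence and step count, which should exceed that of the chosen plan by several operations.

Alternative 3: the cuts are C4a–C4, C4–C3 and O1–C2. Palladium catalysis in diethylamine would combine tert-butyl (2R)-2-(2,6-dihydroxy-3-iodo-4-methoxyphenyl)piperidine-1-carboxylate A6, carbon monoxide A4 and phenylacetylene A7. The ortho hydroxyl would close onto the ynone to give tert-butyl (2R)-2-(7-hydroxy-5-methoxy-4-oxo-2-phenyl-4H-chromen-8-yl)piperidine-1-carboxylate A8, which is the same compound as 17.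
- In favour: the three-component flavone synthesis is known chemistry, so this alternative is better on precedent. A6 derives from a symmetric resorcinol, so mono-iodination is unambiguous. No desilylation is needed after the key step, which saves one operation there.
- Against: the hard problem, an enantiopure 2-arylpiperidine with two ortho oxygens, is only moved earlier and needs its own asymmetric sequence. 5-Exo closure to an aurone competes. C2' must survive more steps on an electron-rich resorcinol, where ionisation is easier than on the chromone. A4 must be handled.
- Comparison: better on mechanism, equal in the final deprotection, equal or slightly worse in total steps, and less convergent. Because it is known chemistry it serves as the fallback for the key step, reached from 14.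

Key step: step 8

## Route

Step 1
Reactants: 1 dimethyl 1,3-acetonedicarboxylate (dimethyl 3-oxopentanedioate)
Product: 3 dimethyl (E)-3-methoxypent-2-enedioate, via dimethyl 3,3-dimethoxypentanedioate 2 (not isolated)
Conditions: HC(OMe)3, cat. H2SO4, MeOH, reflux; then distil off MeOH
Reagents that add atoms: trimethyl orthoformate, COC(OC)OC
Why: Acid-catalysed ketalisation by the orthoester and loss of methanol from ketal 2 on distillation give the conjugated β-methoxy enoate (enol ether formation from a β-keto ester); the E isomer, with the ester trans to methoxy, is the thermodynamic one, and any Z isomer converges later through the easy 1,3-proton shift of glutaconates.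

Step 2
Reactants: 3 dimethyl (E)-3-methoxypent-2-enedioate
Product: 4 (E)-3-methoxypent-2-enedioic acid
Conditions: NaOH, H2O–MeOH, 0 °C to rt; then cold 2 M HCl to pH 2, EtOAc extraction
Reagents that add atoms: sodium hydroxide, [Na+].[OH-]
Why: Saponification of both methyl esters; the β-methoxyacrylate is a vinylogous carbonate that resists hydroxide and brief cold acid, and the low temperature guards against decarboxylation of the β,γ-unsaturated acid.

Step 3
Reactants: 4 (E)-3-methoxypent-2-enedioic acid
Product: 5 4-methoxy-2H-pyran-2,6(3H)-dione (3-methoxyglutaconic anhydride)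
Conditions: Ac2O, 15–20 °C; evaporate, crystallise
Reagents that add atoms: none
Why: Cyclodehydration of a glutaconic acid to its six-membered anhydride, as in the cold acetic anhydride closure of acetonedicarboxylic acid; in the E diacid the vinylic carboxyl is already cis to the CH2CO2H arm, and the short, cool reaction avoids O-acetylation of the enol form.

Step 4
Reactants: 6 3-phenylprop-2-ynoic acid (phenylpropiolic acid)
Product: 7 3-phenylprop-2-ynoyl chloride
Conditions: (COCl)2, cat. DMF, CH2Cl2, 0 °C to rt; evaporate, use at once
Reagents that add atoms: oxalyl chloride, O=C(Cl)C(Cl)=O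
Why: Acid chloride formation through the catalytic chloroiminium salt from DMF; room temperature avoids the thermal self-condensation to which phenylpropiolic acid derivatives are prone.

Step 5
Reactants: 5 4-methoxy-2H-pyran-2,6(3H)-dione; 7 3-phenylprop-2-ynoyl chloride
Product: 9 5-methoxy-2-phenyl-4H,7H-pyrano[2,3-b]pyran-4,7-dione, via C-acylated hydroxypyrone 8 (not isolated)
Conditions: pyridine, CH2Cl2, −10 °C to rt; then DMAP (cat.), rt; cold dilute acid wash, crystallise
Reagents that add atoms: none
Why: C-acylation of the strongly acidic cyclic anhydride through its pyridinium enolate (any O-acyl isomer being relayed to carbon by DMAP, as with acyl Meldrum's acids and 2-acylglutaconic anhydrides) gives 8, whose C6 hydroxyl then adds to the ynone β-carbon in a 6-endo-dig oxa-Michael closure under nucleophilic catalysis; the anhydride is symmetric and its C4 oxygen is methylated, so only one acylation site and one ring closure exist.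

Step 6
Reactants: 10 (2R)-1-(tert-butoxycarbonyl)piperidine-2-carboxylic acid ((R)-N-Boc-pipecolic acid)
Product: 11 1-tert-butyl 2-methyl (2R)-piperidine-1,2-dicarboxylate
Conditions: MeI, K2CO3, DMF, rt
Reagents that add atoms: iodomethane, CI
Why: SN2 O-alkylation of the carboxylate; the carbonyl group is never activated, so C2' cannot epimerise and the carbamate is untouched.

Step 7
Reactants: 11 1-tert-butyl 2-methyl (2R)-piperidine-1,2-dicarboxylate
Product: 14 tert-butyl (2R)-2-[(triisopropylsilyloxy)ethynyl]piperidine-1-carboxylate, via lithium dibromoenolate 12 (not isolated), via lithium ynolate 13 (not isolated)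
Conditions: CH2Br2, lithium 2,2,6,6-tetramethylpiperidide (LiTMP), THF, −78 °C; n-BuLi, −78 to 0 °C; i-Pr3SiOTf, −78 to 0 °C
Reagents that add atoms: dibromomethane, BrCBr; triisopropylsilyl trifluoromethanesulfonate, CC(C)[Si](OS(=O)(=O)C(F)(F)F)(C(C)C)C(C)C
Why: Kowalski ester homologation stopped at the ynolate: dibromomethyllithium adds to the ester, enolate 12 undergoes bromine–lithium exchange and 1,2-shift of the piperidinyl carbon to give ynolate 13, and the bulky silyl triflate silylates 13 on oxygen; C2' migrates as an intact sp3 carbon with retention and is never deprotonated, since the CHBr2 proton is the acidic one and the carbamate has no N–H.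

Step 8
Reactants: 9 5-methoxy-2-phenyl-4H,7H-pyrano[2,3-b]pyran-4,7-dione; 14 tert-butyl (2R)-2-[(triisopropylsilyloxy)ethynyl]piperidine-1-carboxylate
Product: 16 tert-butyl (2R)-2-[5-methoxy-4-oxo-2-phenyl-7-(triisopropylsilyloxy)-4H-chromen-8-yl]piperidine-1-carboxylate, via bridged lactone adduct 15 (not isolated)
Conditions: toluene, 110 °C, sealed tube, argon (−CO2)
Reagents that add atoms: none
Why: Proposed new method: the alkyne carbon bearing the piperidine, the nucleophilic carbon β to the silyloxy group, should attack C8a of 9, the pyrone terminus that is β to the C4 ketone and δ to the C7 lactone carbonyl, and the resulting silyl ketenium carbon should be trapped by C6, made nucleophilic by the C5 methoxy group, in a concerted but strongly asynchronous or stepwise inverse-demand [4+2] that forms C8–C8a and C6–C7. Bridged lactone 15 then loses CO2 (O8 and C7 of 9) in a thermally allowed retro-[4+2], which aromatises ring A and makes the sequence irreversible. The closest known reaction type is the Diels–Alder addition of ynamines and alkoxyalkynes to electron-poor 2-pyrones with extrusion of CO2 to benzenes; a fused, doubly oxygenated 2-pyrone and a silyl ynol ether have not been combined in this way. Ring A closes by intermolecular [4+2] cycloaddition across the diene termini C6 and C8a (in the stepwise limit a 6-exo-dig attack of C6 on the ketenium carbon) followed by cycloreversion; no stereocentre is created, the two bridgehead centres of 15 vanish on aromatisation, and C2' is carried unchanged from 10 because no bond to it is touched and the medium is neutral. Regioselectivity rests on matched polarisation: the largest HOMO coefficient of 14 meets the most electrophilic diene terminus, whereas the reverse orientation would pair the two donor-bearing carbons. Chemoselectivity over [2+2] addition at C2=C3 should follow from the phenyl group, which hinders and conjugatively deactivates C2, while C8a is activated by two carbonyl groups; heat is preferred to AgNTf2 because a silver-bound ketenium could be captured by the carbamate carbonyl oxygen in a six-membered closure. The triisopropylsilyl group is chosen because such ynol ethers tolerate 110 °C without 1,3-silyl shift to the silylketene.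

Step 9
Reactants: 16 tert-butyl (2R)-2-[5-methoxy-4-oxo-2-phenyl-7-(triisopropylsilyloxy)-4H-chromen-8-yl]piperidine-1-carboxylate
Product: 17 tert-butyl (2R)-2-(7-hydroxy-5-methoxy-4-oxo-2-phenyl-4H-chromen-8-yl)piperidine-1-carboxylate
Conditions: Bu4NF, AcOH, THF, 0 °C
Reagents that add atoms: none
Why: Fluoride cleavage of an aryl silyl ether, fast because the 7-oxyflavone oxygen is a good leaving group; acetic acid buffering keeps the phenol protonated so that the γ-pyranone and the C2'–N bond are not exposed to a basic phenoxide, and the carbamate is inert.

Step 10
Reactants: 17 tert-butyl (2R)-2-(7-hydroxy-5-methoxy-4-oxo-2-phenyl-4H-chromen-8-yl)piperidine-1-carboxylate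
Product: 18 7-hydroxy-5-methoxy-2-phenyl-8-[(2R)-piperidin-2-yl]-4H-chromen-4-one (target)
Conditions: CF3CO2H, CH2Cl2, 0 °C; then aq. NaHCO3
Reagents that add atoms: none
Why: Acidolysis of the tert-butyl carbamate with loss of 2-methylpropene and CO2; the low temperature and short contact time are meant to prevent reversible ionisation of the benzylic C2'–N bond, and bicarbonate liberates the free base without exposing the γ-pyranone to hydroxide.

## Compound list

1 | dimethyl 3-oxopentanedioate (dimethyl 1,3-acetonedicarboxylate) | COC(=O)CC(=O)CC(=O)OC | starting material
2 | dimethyl 3,3-dimethoxypentanedioate | COC(=O)CC(OC)(OC)CC(=O)OC | intermediate (not isolated)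
3 | dimethyl (E)-3-methoxypent-2-enedioate | COC(=O)C/C(OC)=C\C(=O)OC | intermediate
4 | (E)-3-methoxypent-2-enedioic acid | OC(=O)C/C(OC)=C\C(=O)O | intermediate
5 | 4-methoxy-2H-pyran-2,6(3H)-dione (3-methoxyglutaconic anhydride) | COC1=CC(=O)OC(=O)C1 | intermediate
6 | 3-phenylprop-2-ynoic acid (phenylpropiolic acid) | OC(=O)C#Cc1ccccc1 | starting material
7 | 3-phenylprop-2-ynoyl chloride | ClC(=O)C#Cc1ccccc1 | intermediate
8 | 6-hydroxy-4-methoxy-5-(3-phenylprop-2-ynoyl)-2H-pyran-2-one | COC1=CC(=O)OC(O)=C1C(=O)C#Cc1ccccc1 | intermediate (not isolated)
9 | 5-methoxy-2-phenyl-4H,7H-pyrano[2,3-b]pyran-4,7-dione | COC1=CC(=O)OC2=C1C(=O)C=C(c1ccccc1)O2 | intermediate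
10 | (2R)-1-(tert-butoxycarbonyl)piperidine-2-carboxylic acid | OC(=O)[C@H]1CCCCN1C(=O)OC(C)(C)C | starting material
11 | 1-tert-butyl 2-methyl (2R)-piperidine-1,2-dicarboxylate | COC(=O)[C@H]1CCCCN1C(=O)OC(C)(C)C | intermediate
12 | lithium 2,2-dibromo-1-[(2R)-1-(tert-butoxycarbonyl)piperidin-2-yl]ethen-1-olate | [Li+].[O-]C(=C(Br)Br)[C@H]1CCCCN1C(=O)OC(C)(C)C | intermediate (not isolated)
13 | lithium 2-[(2R)-1-(tert-butoxycarbonyl)piperidin-2-yl]ethyn-1-olate | [Li+].[O-]C#C[C@H]1CCCCN1C(=O)OC(C)(C)C | intermediate (not isolated)
14 | tert-butyl (2R)-2-[(triisopropylsilyloxy)ethynyl]piperidine-1-carboxylate | CC(C)[Si](OC#C[C@H]1CCCCN1C(=O)OC(C)(C)C)(C(C)C)C(C)C | intermediate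
15 | 2-oxabicyclo[2.2.2]octa-5,7-dien-3-one adduct of 9 and 14: C8a and C6 of 9 are the bridgeheads, O8–C7(=O) is the lactone bridge, C4a=C5(OMe) and C(piperidinyl)=C(OSi(i-Pr)3) are the alkene bridges, the piperidinyl-bearing carbon on C8a; both bridgehead diastereomers, C2' R | COC1=C2C(=O)C=C(c3ccccc3)OC23OC(=O)C1C(O[Si](C(C)C)(C(C)C)C(C)C)=C3[C@H]1CCCCN1C(=O)OC(C)(C)C | intermediate (not isolated)
16 | tert-butyl (2R)-2-[5-methoxy-4-oxo-2-phenyl-7-(triisopropylsilyloxy)-4H-chromen-8-yl]piperidine-1-carboxylate | COc1cc(O[Si](C(C)C)(C(C)C)C(C)C)c([C@H]2CCCCN2C(=O)OC(C)(C)C)c2oc(-c3ccccc3)cc(=O)c12 | intermediate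
17 | tert-butyl (2R)-2-(7-hydroxy-5-methoxy-4-oxo-2-phenyl-4H-chromen-8-yl)piperidine-1-carboxylate | COc1cc(O)c([C@H]2CCCCN2C(=O)OC(C)(C)C)c2oc(-c3ccccc3)cc(=O)c12 | intermediate
18 | 7-hydroxy-5-methoxy-2-phenyl-8-[(2R)-piperidin-2-yl]-4H-chromen-4-one | COc1cc(O)c([C@H]2CCCCN2)c2oc(-c3ccccc3)cc(=O)c12 | target

## Step count and least certain steps

Total step count: 10. Longest linear sequence: 7 steps (steps 1, 2, 3, 5, 8, 9, 10, from 1 to 18).

**Step 8 (key step).** The push–pull diene may react too slowly, so that thermal decay of the ynol ether overtakes cycloaddition. Other possible failures are [2+2] addition at the C2=C3 enone, hetero-[4+2] addition across O=C4–C4a=C8a, and reversal of the regiochemical sense. The fallback uses known chemistry, sets out from 14 and builds ring A first and ring C last.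
- Commercial 3-ethoxycyclobut-2-en-1-one would be converted by acid-catalysed alkoxy exchange in methanol into 3-methoxycyclobut-2-en-1-one F1.
- Heating F1 with 14 in toluene at 110 °C (Danheiser benzannulation: vinylketene formation, [2+2] with the ynol ether, 4π opening, 6π closure) should give tert-butyl (2R)-2-[2-hydroxy-4-methoxy-6-(triisopropylsilyloxy)phenyl]piperidine-1-carboxylate F2. The ketene carbon bonds to the piperidinyl-bearing alkyne carbon.
- Bu4NF/AcOH would give the symmetric tert-butyl (2R)-2-(2,6-dihydroxy-4-methoxyphenyl)piperidine-1-carboxylate F3.
- One equivalent of N-iodosuccinimide in CH2Cl2 at −20 °C would give tert-butyl (2R)-2-(2,6-dihydroxy-3-iodo-4-methoxyphenyl)piperidine-1-carboxylate F4. The two open positions are equivalent.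
- PdCl2(PPh3)2, CO (1 atm), phenylacetylene and Et2NH at 60 °C (carbonylative alkynylation, then 6-endo closure of the ortho hydroxyl) would return the route at 17.

**Step 5.** Acylation may stop at oxygen without acyl migration, the anhydride ring may open under the amine base, or closure may go 5-exo. The fallback sets out from 5 and replaces the redox-neutral alkyne addition by an oxidative enone cyclisation. C-acylation with cinnamoyl chloride (pyridine, then cat. DMAP, CH2Cl2) would give 6-hydroxy-4-methoxy-5-[(2E)-3-phenylprop-2-enoyl]-2H-pyran-2-one F5. Catalytic I2 in DMSO at 100 °C, as for the closure of 2'-hydroxychalcones to flavones, would return the route at 9.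

**Step 7.** Butyllithium may attack the carbamate while the mixture warms, the carbenoid rearrangement may be incomplete, or the ynolate may be silylated on carbon. The fallback sets out from 11 and makes the ynolate by oxidation of an acetylide.
- i-Bu2AlH in CH2Cl2 at −78 °C would give tert-butyl (2R)-2-formylpiperidine-1-carboxylate F6.
- CBr4/PPh3 (Corey–Fuchs) would give tert-butyl (2R)-2-(2,2-dibromoethenyl)piperidine-1-carboxylate F7.
- Two equivalents of n-BuLi at −78 °C would give the lithium acetylide of tert-butyl (2R)-2-ethynylpiperidine-1-carboxylate F8.
- t-BuOOLi (from t-BuOOH and LiN(SiMe3)2) would oxidise F8 to ynolate 13, and i-Pr3SiOTf would then return the route at 14.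

**Step 10.** The configuration at C2' may erode through reversible acid-promoted opening of the benzylic C2'–N bond, and the tert-butyl cation may alkylate C6 of ring A. The fallback sets out from 16 and avoids protic acid altogether. Me3SiOTf with 2,6-lutidine in CH2Cl2 at 0 °C would convert the carbamate into trimethylsilyl (2R)-2-[5-methoxy-4-oxo-2-phenyl-7-(triisopropylsilyloxy)-4H-chromen-8-yl]piperidine-1-carboxylate F9. Bu4NF/AcOH in THF–MeOH would then remove both silyl groups, the carbamic acid losing CO2, and return the route at 18.

## Further compounds

F1 | step 8 | 3-methoxycyclobut-2-en-1-one | COC1=CC(=O)C1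
F2 | step 8 | tert-butyl (2R)-2-[2-hydroxy-4-methoxy-6-(triisopropylsilyloxy)phenyl]piperidine-1-carboxylate | COc1cc(O)c([C@H]2CCCCN2C(=O)OC(C)(C)C)c(O[Si](C(C)C)(C(C)C)C(C)C)c1
F3 | step 8 | tert-butyl (2R)-2-(2,6-dihydroxy-4-methoxyphenyl)piperidine-1-carboxylate | COc1cc(O)c([C@H]2CCCCN2C(=O)OC(C)(C)C)c(O)c1
F4 | step 8 | tert-butyl (2R)-2-(2,6-dihydroxy-3-iodo-4-methoxyphenyl)piperidine-1-carboxylate | COc1cc(O)c([C@H]2CCCCN2C(=O)OC(C)(C)C)c(O)c1I
F5 | step 5 | 6-hydroxy-4-methoxy-5-[(2E)-3-phenylprop-2-enoyl]-2H-pyran-2-one | COC1=CC(=O)OC(O)=C1C(=O)/C=C/c1ccccc1
F6 | step 7 | tert-butyl (2R)-2-formylpiperidine-1-carboxylate | O=C[C@H]1CCCCN1C(=O)OC(C)(C)C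
F7 | step 7 | tert-butyl (2R)-2-(2,2-dibromoethenyl)piperidine-1-carboxylate | BrC(Br)=C[C@H]1CCCCN1C(=O)OC(C)(C)C
F8 | step 7 | lithium acetylide of tert-butyl (2R)-2-ethynylpiperidine-1-carboxylate | [Li]C#C[C@H]1CCCCN1C(=O)OC(C)(C)C
F9 | step 10 | trimethylsilyl (2R)-2-[5-methoxy-4-oxo-2-phenyl-7-(triisopropylsilyloxy)-4H-chromen-8-yl]piperidine-1-carboxylate | COc1cc(O[Si](C(C)C)(C(C)C)C(C)C)c([C@H]2CCCCN2C(=O)O[Si](C)(C)C)c2oc(-c3ccccc3)cc(=O)c12
A1 | alternative 1 | N-[(4E)-5-(7-hydroxy-5-methoxy-4-oxo-2-phenyl-4H-chromen-8-yl)pent-4-en-1-yl]-2-nitrobenzenesulfonamide | COc1cc(O)c(/C=C/CCCNS(=O)(=O)c2ccccc2[N+](=O)[O-])c2oc(-c3ccccc3)cc(=O)c12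
A2 | alternative 1 | 7-hydroxy-5-methoxy-8-[(2R)-1-(2-nitrophenylsulfonyl)piperidin-2-yl]-2-phenyl-4H-chromen-4-one | COc1cc(O)c([C@H]2CCCCN2S(=O)(=O)c2ccccc2[N+](=O)[O-])c2oc(-c3ccccc3)cc(=O)c12
A3 | alternative 2 | tert-butyl N-[(1R)-1-(7-benzyloxy-5-methoxy-4-oxo-2-phenyl-4H-chromen-8-yl)but-3-en-1-yl]carbamate | COc1cc(OCc2ccccc2)c([C@@H](CC=C)NC(=O)OC(C)(C)C)c2oc(-c3ccccc3)cc(=O)c12
A4 | alternative 2 | carbon monoxide | [C-]#[O+]
A5 | alternative 2 | tert-butyl (2R)-2-(7-benzyloxy-5-methoxy-4-oxo-2-phenyl-4H-chromen-8-yl)-3,4-dihydro-2H-pyridine-1-carboxylate | COc1cc(OCc2ccccc2)c([C@H]2CCC=CN2C(=O)OC(C)(C)C)c2oc(-c3ccccc3)cc(=O)c12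
A6 | alternative 3 | tert-butyl (2R)-2-(2,6-dihydroxy-3-iodo-4-methoxyphenyl)piperidine-1-carboxylate | COc1cc(O)c([C@H]2CCCCN2C(=O)OC(C)(C)C)c(O)c1I
A7 | alternative 3 | phenylacetylene | C#Cc1ccccc1
A8 | alternative 3 | tert-butyl (2R)-2-(7-hydroxy-5-methoxy-4-oxo-2-phenyl-4H-chromen-8-yl)piperidine-1-carboxylate | COc1cc(O)c([C@H]2CCCCN2C(=O)OC(C)(C)C)c2oc(-c3ccccc3)cc(=O)c12
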